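**Retrosynthetic overview**
1. Feature: in each naphthalene the ring C5'–C8' carries OH on C5', the central biaryl bond on C6', H on C7' and the isoquinoline on C8'. With an oxygen bridge from C5' to C8', this ring is a furan bearing the aryl group on C2 and the other furan on C4. The 4'-methoxy-2'-methyl benzo ring is 3-methoxy-5-methylbenzyne.
2. Last disconnections: the C1=N bond of the dihydroisoquinoline (ring D) goes back to an acetyl group and a phthaloyl-masked amine. Three benzyl ethers and one trifluoroacetamide are the other masks.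
3. Key disconnection: C8'–C8a' and C4a'–C5' are cut in both naphthalenes at once, which leads to a 5,5'-diaryl-3,3'-bifuran and two arynes. The bifuran already holds all three biaryl bonds.
4. Bifuran: Suzuki coupling of two 2-aryl-4-bromofurans, each made from an aryl iodide and 4-bromo-2-furylzinc chloride. Both aryl iodides come from one (R)-1-arylpropan-2-amine, made from an aryl Grignard reagent and the D-alaninol-derived cyclic sulfamidate.
5. Ring order: the nitrogen ring of the tetrahydroisoquinoline (ring T) is formed first, then the two naphthalene carbocycles together, and last the nitrogen ring of ring D.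

Key step: step 21

Assumption: the SMILES fixes only the three stereocentres (C3 of ring D, C1 and C3 of ring T, all R) and leaves the two hindered isoquinoline–naphthalene axes open. The route does not control these axes, so the late compounds are expected as atropo-diastereomers, to be separated by HPLC.
Numbering: isoquinoline atoms are C1–C8a and naphthalene atoms C1'–C8a'. In the open-chain ring D blocks the arene carbons carry the isoquinoline numbers they will have later.

**Route**

Step 1
Reactants: 1 3-methoxy-5-methylphenol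
Product: 2 3-methoxy-5-methylphenyl isopropylcarbamate
Conditions: i-PrNCO, Et3N (cat.), CH2Cl2, rt
Reagents that add atoms: isopropyl isocyanate, CC(C)N=C=O
Why: Base-catalysed addition of the phenol to the isocyanate (carbamoylation) installs the directing group for the next step.

Step 2
Reactants: 2 3-methoxy-5-methylphenyl isopropylcarbamate
Product: 6 3-methoxy-5-methyl-2-(trimethylsilyl)phenyl isopropylcarbamate, via N-silyl carbamate 3 (not isolated), via aryllithium 4 (not isolated), via doubly silylated carbamate 5 (not isolated)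
Conditions: TBSOTf, TMEDA, Et2O, 0 °C to rt; n-BuLi (2 equiv), TMEDA, −78 °C; Me3SiCl, −78 °C to rt; aq. NaHSO4
Reagents that add atoms: chlorotrimethylsilane, C[Si](C)(C)Cl; held only by 3–5: tert-butyldimethylsilyl triflate, CC(C)(C)[Si](C)(C)OS(=O)(=O)C(F)(F)F; held only by 4: n-butyllithium, [Li]CCCC
Why: Directed ortho-metalation, in which the transiently N-silylated carbamate and the methoxy group together steer lithiation to the carbon between them, Me3SiCl traps the aryllithium, and the N-silyl group falls off in the acidic work-up.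

Step 3
Reactants: 6 3-methoxy-5-methyl-2-(trimethylsilyl)phenyl isopropylcarbamate
Product: 8 3-methoxy-5-methyl-2-(trimethylsilyl)phenyl trifluoromethanesulfonate, via silylphenol 7 (not isolated)
Conditions: DBU, Et2NH, MeCN, 40 °C; then PhNTf2, rt
Reagents that add atoms: N-phenylbis(trifluoromethanesulfonimide), O=S(=O)(N(c1ccccc1)S(=O)(=O)C(F)(F)F)C(F)(F)F
Why: Base-induced E1cB loss of isopropyl isocyanate (trapped by Et2NH) frees the phenolate without acid, so the labile C–Si bond survives, and O-triflation in the same flask gives the o-silylaryl triflate.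

Step 4
Reactants: 9 1,3-bis(benzyloxy)-5-bromobenzene; 10 tert-butyl (R)-4-methyl-1,2,3-oxathiazolidine-3-carboxylate 2,2-dioxide (commercial, derived from D-alaninol)
Product: 14 (R)-1-[3,5-bis(benzyloxy)phenyl]propan-2-amine, via aryl Grignard reagent 11 (not isolated), via N-Boc sulfamate salt 12 (not isolated), via N-Boc amine 13 (not isolated)
Conditions: Mg, THF, reflux; CuI (10 mol%), 10, −20 °C to rt; HCl (4 M in dioxane), MeOH, rt; aq. NaOH
Reagents that add atoms: magnesium, [Mg] (held only by 11 and 12)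
Why: Copper-catalysed SN2 opening of the cyclic sulfamidate by the Grignard reagent takes place at the primary CH2–O carbon, so the (R)-centre from D-alaninol is untouched, and acid then hydrolyses the N-sulfate and the Boc group.

Step 5
Reactants: 14 (R)-1-[3,5-bis(benzyloxy)phenyl]propan-2-amine
Product: 15 (R)-N-{1-[3,5-bis(benzyloxy)phenyl]propan-2-yl}acetamide
Conditions: Ac2O, Et3N, CH2Cl2, 0 °C to rt
Reagents that add atoms: acetic anhydride, CC(=O)OC(C)=O
Why: Plain N-acetylation of the primary amine supplies C1 and its methyl group for ring T.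

Step 6
Reactants: 15 (R)-N-{1-[3,5-bis(benzyloxy)phenyl]propan-2-yl}acetamide
Product: 16 (R)-6,8-bis(benzyloxy)-1,3-dimethyl-3,4-dihydroisoquinoline
Conditions: POCl3, MeCN, reflux; aq. NaOH
Reagents that add atoms: none
Why: Bischler–Napieralski cyclodehydration, in which the nitrilium ion attacks one of two equivalent positions (ortho to the side chain, para to a benzyloxy group), so only one regioisomer can form and C3 is unaffected.

Step 7
Reactants: 16 (R)-6,8-bis(benzyloxy)-1,3-dimethyl-3,4-dihydroisoquinoline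
Product: 17 (1R,3R)-6,8-bis(benzyloxy)-1,3-dimethyl-1,2,3,4-tetrahydroisoquinoline
Conditions: AlMe3, then LiAlH4, THF, −78 to 0 °C
Reagents that add atoms: none
Why: This is the known trans-selective imine reduction of this ring system, in which AlMe3 binds nitrogen on the face away from the pseudoaxial C3 methyl group, hydride reaches C1 from the face bearing that methyl group, and C1 is therefore set as (R), trans to C3, under substrate control.

Step 8
Reactants: 17 (1R,3R)-6,8-bis(benzyloxy)-1,3-dimethyl-1,2,3,4-tetrahydroisoquinoline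
Product: 18 (1R,3R)-6,8-bis(benzyloxy)-1,3-dimethyl-2-(trifluoroacetyl)-1,2,3,4-tetrahydroisoquinoline
Conditions: (CF3CO)2O, Et3N, CH2Cl2, 0 °C
Reagents that add atoms: trifluoroacetic anhydride, O=C(OC(=O)C(F)(F)F)C(F)(F)F
Why: N-acylation masks the secondary amine, which would otherwise add to the aryne, as an acid-stable tertiary amide with no N–H.

Step 9
Reactants: 18 (1R,3R)-6,8-bis(benzyloxy)-1,3-dimethyl-2-(trifluoroacetyl)-1,2,3,4-tetrahydroisoquinoline
Product: 19 (1R,3R)-6,8-bis(benzyloxy)-5-iodo-1,3-dimethyl-2-(trifluoroacetyl)-1,2,3,4-tetrahydroisoquinoline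
Conditions: NIS, CF3CO2H (cat.), MeCN, rt
Reagents that add atoms: N-iodosuccinimide, O=C1CCC(=O)N1I
Why: Electrophilic aromatic iodination goes to C5 (para to the 8-benzyloxy and ortho to the 6-benzyloxy group) because C7 is shielded between two benzyloxy groups, the usual outcome when 6,8-dialkoxytetrahydroisoquinolines are halogenated.

Step 10
Reactants: 20 2,4-dibromofuran
Product: 22 (4-bromofuran-2-yl)zinc chloride (THF solution used in steps 11 and 19), via 4-bromo-2-furyllithium 21 (not isolated)
Conditions: n-BuLi (1.0 equiv), Et2O, −78 °C; ZnCl2 (THF), −78 to 0 °C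
Reagents that add atoms: zinc dichloride, Cl[Zn]Cl; held only by 21: n-butyllithium, [Li]CCCC
Why: Bromine–lithium exchange is faster at the alpha position, where the ring oxygen stabilises the carbanion, and transmetalation to zinc gives a reagent that keeps the beta bromine and tolerates carbonyl groups.

Step 11
Reactants: 19 (1R,3R)-6,8-bis(benzyloxy)-5-iodo-1,3-dimethyl-2-(trifluoroacetyl)-1,2,3,4-tetrahydroisoquinoline; 22 (4-bromofuran-2-yl)zinc chloride
Product: 23 (1R,3R)-6,8-bis(benzyloxy)-5-(4-bromofuran-2-yl)-1,3-dimethyl-2-(trifluoroacetyl)-1,2,3,4-tetrahydroisoquinoline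
Conditions: 22 (1.5 equiv), PdCl2(dppf) (5 mol%), THF, 50 °C
Reagents that add atoms: none
Why: Negishi coupling, in which zerovalent palladium inserts into the aryl carbon–iodine bond much faster than into the furan beta carbon–bromine bond, and the small furylzinc reagent reaches the doubly ortho-substituted centre.

Step 12
Reactants: 23 (1R,3R)-6,8-bis(benzyloxy)-5-(4-bromofuran-2-yl)-1,3-dimethyl-2-(trifluoroacetyl)-1,2,3,4-tetrahydroisoquinoline
Product: 24 (1R,3R)-6,8-bis(benzyloxy)-1,3-dimethyl-5-[4-(pinacolboryl)furan-2-yl]-2-(trifluoroacetyl)-1,2,3,4-tetrahydroisoquinoline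
Conditions: B2pin2, PdCl2(dppf), KOAc, 1,4-dioxane, 85 °C
Reagents that add atoms: bis(pinacolato)diboron, CC1(C)OB(OC1(C)C)B1OC(C)(C)C(C)(C)O1
Why: Miyaura borylation at the unhindered furan carbon–bromine bond, with KOAc too weak a base to harm the trifluoroacetamide or to start a Suzuki homocoupling.

Step 13
Reactants: 14 (R)-1-[3,5-bis(benzyloxy)phenyl]propan-2-amine
Product: 25 (R)-2-{1-[3,5-bis(benzyloxy)phenyl]propan-2-yl}isoindoline-1,3-dione
Conditions: phthalic anhydride, Et3N (cat.), toluene, reflux, Dean–Stark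
Reagents that add atoms: phthalic anhydride, O=C1OC(=O)c2ccccc12
Why: Condensation to the phthalimide removes both N–H bonds, so the nitrogen can neither add to the aryne nor close onto the ketone that comes next, and the stereocentre is not at risk.

Step 14
Reactants: 25 (R)-2-{1-[3,5-bis(benzyloxy)phenyl]propan-2-yl}isoindoline-1,3-dione
Product: 26 (R)-2-{1-[2-acetyl-3,5-bis(benzyloxy)phenyl]propan-2-yl}isoindoline-1,3-dione
Conditions: AcCl, SnCl4, CH2Cl2, −40 to −10 °C
Reagents that add atoms: acetyl chloride, CC(=O)Cl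
Why: Friedel–Crafts acylation takes one of the two equivalent positions ortho to the side chain and para to a benzyloxy group rather than the site between the two benzyloxy groups, as with orcinol diethers, and the low temperature keeps SnCl4 from cleaving the benzyl ethers.

Step 15
Reactants: 26 (R)-2-{1-[2-acetyl-3,5-bis(benzyloxy)phenyl]propan-2-yl}isoindoline-1,3-dione
Product: 27 (R)-2-{1-[2-acetyl-3,5-dihydroxyphenyl]propan-2-yl}isoindoline-1,3-dione
Conditions: H2 (1 atm), Pd/C, EtOAc–MeOH, rt
Reagents that add atoms: none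
Why: Catalytic hydrogenolysis frees both phenols, which the next step needs for its regiochemistry, while the acetyl group is twisted by two ortho substituents, becomes chelated by the new 8-OH, and is therefore not reduced.

Step 16
Reactants: 27 (R)-2-{1-[2-acetyl-3,5-dihydroxyphenyl]propan-2-yl}isoindoline-1,3-dione
Product: 28 (R)-2-{1-[2-acetyl-3,5-dihydroxy-4-iodophenyl]propan-2-yl}isoindoline-1,3-dione
Conditions: I2 (0.4 equiv), HIO3 (0.2 equiv), EtOH–H2O, 35 °C
Reagents that add atoms: iodine, [I][I]; iodic acid, OI(=O)=O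
Why: In this electrophilic iodination of a chelated resorcinol the hydrogen bond between 8-OH and the acetyl group fixes C6–C7 as the enol double bond of the free 6-OH, so iodine enters C7 between the hydroxyl groups as it does in 2,4-dihydroxyacetophenone, and C5 is further shielded by the branched side chain.

Step 17
Reactants: 28 (R)-2-{1-[2-acetyl-3,5-dihydroxy-4-iodophenyl]propan-2-yl}isoindoline-1,3-dione
Product: 29 (R)-2-{1-[2-acetyl-5-(benzyloxy)-3-hydroxy-4-iodophenyl]propan-2-yl}isoindoline-1,3-dione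
Conditions: BnBr (1.05 equiv), K2CO3, acetone, reflux
Reagents that add atoms: benzyl bromide, BrCc1ccccc1
Why: Williamson ether synthesis alkylates only the free and more acidic 6-OH (para to the acetyl group), because the 8-OH is tied up in the hydrogen bond to the ketone.

Step 18
Reactants: 29 (R)-2-{1-[2-acetyl-5-(benzyloxy)-3-hydroxy-4-iodophenyl]propan-2-yl}isoindoline-1,3-dione
Product: 30 (R)-2-{1-[2-acetyl-5-(benzyloxy)-4-iodo-3-methoxyphenyl]propan-2-yl}isoindoline-1,3-dione
Conditions: MeI (excess), K2CO3, DMF, 45 °C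
Reagents that add atoms: iodomethane, IC
Why: Williamson ether synthesis in a polar solvent with excess MeI methylates the remaining chelated 8-OH and so fixes the 8-OMe/6-OBn pattern without ambiguity.

Step 19
Reactants: 30 (R)-2-{1-[2-acetyl-5-(benzyloxy)-4-iodo-3-methoxyphenyl]propan-2-yl}isoindoline-1,3-dione; 22 (4-bromofuran-2-yl)zinc chloride
Product: 31 (R)-2-{1-[2-acetyl-5-(benzyloxy)-4-(4-bromofuran-2-yl)-3-methoxyphenyl]propan-2-yl}isoindoline-1,3-dione
Conditions: 22 (1.5 equiv), PdCl2(dppf) (5 mol%), THF, 50 °C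
Reagents that add atoms: none
Why: Negishi coupling as in step 11, in which the organozinc reagent adds neither to the hindered ketone nor to the imide and the aryl iodide reacts before any furan bromide.

Step 20
Reactants: 31 (R)-2-{1-[2-acetyl-5-(benzyloxy)-4-(4-bromofuran-2-yl)-3-methoxyphenyl]propan-2-yl}isoindoline-1,3-dione; 24 (1R,3R)-6,8-bis(benzyloxy)-1,3-dimethyl-5-[4-(pinacolboryl)furan-2-yl]-2-(trifluoroacetyl)-1,2,3,4-tetrahydroisoquinoline
Product: 32 5-(ring D aryl)-5'-(ring T aryl)-3,3'-bifuran
Conditions: Pd(OAc)2, SPhos, K3PO4, toluene–H2O (10:1), 60 °C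
Reagents that add atoms: none
Why: Suzuki–Miyaura coupling between two unhindered furan beta positions, where the phosphate base at moderate temperature spares the phthalimide, the trifluoroacetamide and the enolisable ketone.

Step 21
Reactants: 32 5-(ring D aryl)-5'-(ring T aryl)-3,3'-bifuran; 8 3-methoxy-5-methyl-2-(trimethylsilyl)phenyl trifluoromethanesulfonate (2 equiv taken up, 3 equiv charged in portions)
Product: 35 protected quateraryl bis-naphthol, via 3-methoxy-5-methylbenzyne 33 (not isolated), via bis-oxabicyclic adduct 34 (not isolated)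
Conditions: CsF, MeCN–toluene (1:1), 25 to 45 °C; then CF3CO2H, CH2Cl2, 0 °C to rt, same flask
Reagents that add atoms: none
Why: CsF removes the silyl group of 8 and triflate leaves, giving aryne 33, which adds across C2 and C5 of each furan of 32 in a concerted but asynchronous [4+2] cycloaddition (aryne–furan Diels–Alder reaction), so each of the two new six-membered carbocycles is closed intermolecularly by two sigma bonds formed together, C8'–C8a' and C4a'–C5'. CF3CO2H then protonates each oxygen bridge of 34 and breaks the C–O bond at the aryl-bearing bridgehead, whose cation is tertiary, benzylic and allylic and is extended at its far end (C6') by the neighbouring furan-derived ring; loss of the proton from the CH bridgehead, directly or after a 1,2-hydride shift and enolisation, leaves the oxygen on C5' as the naphthol, which is the known acid isomerisation of 1,4-epoxy-1,4-dihydronaphthalenes. The four bridgehead stereocentres of 34 arise without control and are erased on aromatisation, 35 gains no stereocentre, the three (R)-centres are spectators, and the two hindered axes become configurationally stable here without control. The selectivity needed is orientational, twice over: the aryl-bearing furan carbon must bond to the aryne carbon remote from the methoxy group, so that OMe ends up peri to OH. What secures it is steric, because the aryl group on the furan has two ortho substituents, stands perpendicular to the furan and clashes with the methoxy group, whose methyl lies on the aryne side since a ring hydrogen blocks its other side; this must outweigh the polarisation of a 3-alkoxyaryne, which alone would pair the remote aryne carbon with the more nucleophilic CH terminus of the furan, and that is why the risk of the route sits here. Ionisation at the CH bridgehead, which the ortho-methoxy group of the benzo ring assists, can lead on only by migration of the crowded aryl group and otherwise recloses, and the acid is added only when all of 8 is used up so that the free naphthols never meet the aryne.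

Step 22
Reactants: 35 protected quateraryl bis-naphthol
Product: 36 pentaphenolic keto phthalimide
Conditions: H2 (1 atm), Pd/C, EtOAc–MeOH, rt
Reagents that add atoms: none
Why: Hydrogenolysis of the three benzyl ethers is done while no C=N bond exists, which avoids both imine reduction and a boron halide that would chelate and strip the methyl ethers lying next to the ketone or peri to OH, and the twisted acetyl group, the imide and the amide are inert.

Step 23
Reactants: 36 pentaphenolic keto phthalimide
Product: 38 korundamine A, via amino ketone 37 (not isolated)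
Conditions: N2H4·H2O, EtOH, reflux, Ar; HPLC
Reagents that add atoms: none
Why: Hydrazinolysis (Ing–Manske cleavage of the phthalimide and acyl transfer from the activated trifluoroacetamide) frees both amines, and the primary amine condenses at once with the neighbouring acetyl group to give the conjugated six-membered cyclic imine without touching any stereocentre.

**Compound list**
1 | 3-methoxy-5-methylphenol | COc1cc(C)cc(O)c1 | starting material
2 | 3-methoxy-5-methylphenyl isopropylcarbamate | COc1cc(C)cc(OC(=O)NC(C)C)c1 | intermediate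
3 | 3-methoxy-5-methylphenyl N-(tert-butyldimethylsilyl)-N-isopropylcarbamate (not isolated) | COc1cc(C)cc(OC(=O)N(C(C)C)[Si](C)(C)C(C)(C)C)c1 | intermediate
4 | 2-lithio derivative of 3 (not isolated) | COc1cc(C)cc(OC(=O)N(C(C)C)[Si](C)(C)C(C)(C)C)c1[Li] | intermediate
5 | 2-trimethylsilyl derivative of 3 (not isolated) | COc1cc(C)cc(OC(=O)N(C(C)C)[Si](C)(C)C(C)(C)C)c1[Si](C)(C)C | intermediate
6 | 3-methoxy-5-methyl-2-(trimethylsilyl)phenyl isopropylcarbamate | COc1cc(C)cc(OC(=O)NC(C)C)c1[Si](C)(C)C | intermediate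
7 | 3-methoxy-5-methyl-2-(trimethylsilyl)phenol, present as its DBU salt (not isolated) | COc1cc(C)cc(O)c1[Si](C)(C)C | intermediate
8 | 3-methoxy-5-methyl-2-(trimethylsilyl)phenyl trifluoromethanesulfonate | COc1cc(C)cc(OS(=O)(=O)C(F)(F)F)c1[Si](C)(C)C | intermediate
9 | 1,3-bis(benzyloxy)-5-bromobenzene | Brc1cc(OCc2ccccc2)cc(OCc2ccccc2)c1 | starting material
10 | tert-butyl (R)-4-methyl-1,2,3-oxathiazolidine-3-carboxylate 2,2-dioxide | C[C@@H]1COS(=O)(=O)N1C(=O)OC(C)(C)C | starting material
11 | 3,5-bis(benzyloxy)phenylmagnesium bromide (not isolated) | Br[Mg]c1cc(OCc2ccccc2)cc(OCc2ccccc2)c1 | intermediate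
12 | bromomagnesium (R)-N-Boc-N-{1-[3,5-bis(benzyloxy)phenyl]propan-2-yl}sulfamate (not isolated) | C(c1cc(OCc2ccccc2)cc(OCc2ccccc2)c1)[C@@H](C)N(C(=O)OC(C)(C)C)S(=O)(=O)O[Mg]Br | intermediate
13 | tert-butyl (R)-{1-[3,5-bis(benzyloxy)phenyl]propan-2-yl}carbamate (not isolated) | C(c1cc(OCc2ccccc2)cc(OCc2ccccc2)c1)[C@@H](C)NC(=O)OC(C)(C)C | intermediate
14 | (R)-1-[3,5-bis(benzyloxy)phenyl]propan-2-amine | C(c1cc(OCc2ccccc2)cc(OCc2ccccc2)c1)[C@@H](C)N | intermediate
15 | (R)-N-{1-[3,5-bis(benzyloxy)phenyl]propan-2-yl}acetamide | C(c1cc(OCc2ccccc2)cc(OCc2ccccc2)c1)[C@@H](C)NC(C)=O | intermediate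
16 | (R)-6,8-bis(benzyloxy)-1,3-dimethyl-3,4-dihydroisoquinoline | c1(OCc3ccccc3)cc(OCc3ccccc3)c2c(c1)C[C@@H](C)N=C2C | intermediate
17 | (1R,3R)-6,8-bis(benzyloxy)-1,3-dimethyl-1,2,3,4-tetrahydroisoquinoline (1,3-trans) | c1(OCc3ccccc3)cc(OCc3ccccc3)c2c(c1)C[C@@H](C)N[C@@H]2C | intermediate
18 | (1R,3R)-6,8-bis(benzyloxy)-1,3-dimethyl-2-(trifluoroacetyl)-1,2,3,4-tetrahydroisoquinoline | c1(OCc3ccccc3)cc(OCc3ccccc3)c2c(c1)C[C@@H](C)N(C(=O)C(F)(F)F)[C@@H]2C | intermediate
19 | (1R,3R)-6,8-bis(benzyloxy)-5-iodo-1,3-dimethyl-2-(trifluoroacetyl)-1,2,3,4-tetrahydroisoquinoline | Ic1c(OCc2ccccc2)cc(OCc2ccccc2)c2c1C[C@@H](C)N(C(=O)C(F)(F)F)[C@@H]2C | intermediate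
20 | 2,4-dibromofuran | Brc1coc(Br)c1 | starting material
21 | 4-bromo-2-furyllithium (not isolated) | [Li]c1cc(Br)co1 | intermediate
22 | (4-bromofuran-2-yl)zinc chloride (THF solution) | Cl[Zn]c1cc(Br)co1 | intermediate
23 | (1R,3R)-6,8-bis(benzyloxy)-5-(4-bromofuran-2-yl)-1,3-dimethyl-2-(trifluoroacetyl)-1,2,3,4-tetrahydroisoquinoline | Brc1coc(-c2c(OCc3ccccc3)cc(OCc3ccccc3)c3c2C[C@@H](C)N(C(=O)C(F)(F)F)[C@@H]3C)c1 | intermediate
24 | (1R,3R)-6,8-bis(benzyloxy)-1,3-dimethyl-5-[4-(4,4,5,5-tetramethyl-1,3,2-dioxaborolan-2-yl)furan-2-yl]-2-(trifluoroacetyl)-1,2,3,4-tetrahydroisoquinoline | CC1(C)OB(OC1(C)C)c1coc(-c2c(OCc3ccccc3)cc(OCc3ccccc3)c3c2C[C@@H](C)N(C(=O)C(F)(F)F)[C@@H]3C)c1 | intermediate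
25 | (R)-2-{1-[3,5-bis(benzyloxy)phenyl]propan-2-yl}isoindoline-1,3-dione | C(c1cc(OCc2ccccc2)cc(OCc2ccccc2)c1)[C@@H](C)N1C(=O)c2ccccc2C1=O | intermediate
26 | (R)-2-{1-[2-acetyl-3,5-bis(benzyloxy)phenyl]propan-2-yl}isoindoline-1,3-dione | CC(=O)c1c(OCc2ccccc2)cc(OCc2ccccc2)cc1C[C@@H](C)N1C(=O)c2ccccc2C1=O | intermediate
27 | (R)-2-{1-[2-acetyl-3,5-dihydroxyphenyl]propan-2-yl}isoindoline-1,3-dione | CC(=O)c1c(O)cc(O)cc1C[C@@H](C)N1C(=O)c2ccccc2C1=O | intermediate
28 | (R)-2-{1-[2-acetyl-3,5-dihydroxy-4-iodophenyl]propan-2-yl}isoindoline-1,3-dione | CC(=O)c1c(O)c(I)c(O)cc1C[C@@H](C)N1C(=O)c2ccccc2C1=O | intermediate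
29 | (R)-2-{1-[2-acetyl-5-(benzyloxy)-3-hydroxy-4-iodophenyl]propan-2-yl}isoindoline-1,3-dione | CC(=O)c1c(O)c(I)c(OCc2ccccc2)cc1C[C@@H](C)N1C(=O)c2ccccc2C1=O | intermediate
30 | (R)-2-{1-[2-acetyl-5-(benzyloxy)-4-iodo-3-methoxyphenyl]propan-2-yl}isoindoline-1,3-dione | CC(=O)c1c(OC)c(I)c(OCc2ccccc2)cc1C[C@@H](C)N1C(=O)c2ccccc2C1=O | intermediate
31 | (R)-2-{1-[2-acetyl-5-(benzyloxy)-4-(4-bromofuran-2-yl)-3-methoxyphenyl]propan-2-yl}isoindoline-1,3-dione | CC(=O)c1c(OC)c(-c2cc(Br)co2)c(OCc2ccccc2)cc1C[C@@H](C)N1C(=O)c2ccccc2C1=O | intermediate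
32 | 3,3'-bifuran with 3-acetyl-6-(benzyloxy)-2-methoxy-4-[(2R)-2-phthalimidopropyl]phenyl on C5 and (1R,3R)-6,8-bis(benzyloxy)-1,3-dimethyl-2-(trifluoroacetyl)-1,2,3,4-tetrahydroisoquinolin-5-yl on C5' | CC(=O)c1c(OC)c(-c2cc(-c3coc(-c4c(OCc5ccccc5)cc(OCc5ccccc5)c5c4C[C@@H](C)N(C(=O)C(F)(F)F)[C@@H]5C)c3)co2)c(OCc2ccccc2)cc1C[C@@H](C)N1C(=O)c2ccccc2C1=O | intermediate
33 | 3-methoxy-5-methylbenzyne (not isolated) | COC1=CC(C)=CC#C1 | intermediate
34 | bis-adduct: both furans of 32 turned into 5-methoxy-7-methyl-1,4-epoxy-1,4-dihydronaphthalenes, aryl on bridgehead C1, link between the two C3 atoms, bridgehead configurations mixed (not isolated) | CC(=O)c1c(OC)c(C23C=C(C4=CC5(c6c(OCc7ccccc7)cc(OCc7ccccc7)c7c6C[C@@H](C)N(C(=O)C(F)(F)F)[C@@H]7C)OC4c4c(OC)cc(C)cc45)C(O2)c2c(OC)cc(C)cc23)c(OCc2ccccc2)cc1C[C@@H](C)N1C(=O)c2ccccc2C1=O | intermediate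
35 | protected quateraryl bis-naphthol: 6',6''-linked bis(5-hydroxy-4-methoxy-2-methylnaphthalene) with the ring D aryl group of 32 on C8' and the ring T group of 32 on C8'' | CC(=O)c1c(OC)c(-c2cc(-c3cc(-c4c(OCc5ccccc5)cc(OCc5ccccc5)c5c4C[C@@H](C)N(C(=O)C(F)(F)F)[C@@H]5C)c4cc(C)cc(OC)c4c3O)c(O)c3c(OC)cc(C)cc23)c(OCc2ccccc2)cc1C[C@@H](C)N1C(=O)c2ccccc2C1=O | intermediate
36 | pentaphenolic keto phthalimide (35 without its three benzyl groups) | CC(=O)c1c(OC)c(-c2cc(-c3cc(-c4c(O)cc(O)c5c4C[C@@H](C)N(C(=O)C(F)(F)F)[C@@H]5C)c4cc(C)cc(OC)c4c3O)c(O)c3c(OC)cc(C)cc23)c(O)cc1C[C@@H](C)N1C(=O)c2ccccc2C1=O | intermediate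
37 | amino ketone (36 without phthaloyl and trifluoroacetyl groups, not isolated) | CC(=O)c1c(OC)c(-c2cc(-c3cc(-c4c(O)cc(O)c5c4C[C@@H](C)N[C@@H]5C)c4cc(C)cc(OC)c4c3O)c(O)c3c(OC)cc(C)cc23)c(O)cc1C[C@@H](C)N | intermediate
38 | korundamine A, (3R) in ring D and (1R,3R) in ring T | COc1c2c(cc(O)c1-c1cc(-c3cc(-c4c(O)cc(O)c5c4C[C@@H](C)N[C@@H]5C)c4cc(C)cc(OC)c4c3O)c(O)c3c(OC)cc(C)cc13)C[C@@H](C)N=C2C | target

**Step count**
Total: 23 steps. Longest linear sequence: 12 steps (9 → 14 → 25 → 26 → 27 → 28 → 29 → 30 → 31 → 32 → 35 → 36 → 38). The ring T branch, 9 → 14 → 15 → 16 → 17 → 18 → 19 → 23 → 24 → 32, is equally long up to 32.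

**Steps most likely to fail**

Step 21.
- What may go wrong: mixed orientation in one or both aryne additions. The reaction may also stall after the first addition because the second furan is shielded. An oxygen bridge may open at the CH bridgehead, followed by aryl migration. With two reacting sites on one advanced substrate, each of these leaks multiplies.
- Fallback: build one naphthalene per half and form the lightly hindered central biaryl bond afterwards by cross-coupling. It sets out from 23 and 31.
- With 8 and CsF, 23 gives the ring T bromo-oxabicycle F1, which acid turns into the ring T 2-bromo-1-naphthol F2.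
- In the same way 31 gives the ring D bromo-oxabicycle F3 and then the ring D 2-bromo-1-naphthol F4. Isomers of the wrong orientation are removed by chromatography at this monomer stage.
- Miyaura borylation of F2 (B2pin2, PdCl2(dppf), KOAc) gives the ring T naphthol boronate F5. Suzuki–Miyaura coupling of F5 with F4 (PdCl2(dppf), K3PO4, dioxane–H2O) comes back to the route at 35.

Step 16.
- What may go wrong: attack of the iodinating agent at C5 (para to the chelated hydroxyl) instead of, or as well as, C7, and over-iodination.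
- Fallback: block C5 first. It sets out from 27.
- SO2Cl2 (1 equiv, Et2O–CH2Cl2, 0 °C) chlorinates the position next to the side chain, the site that chlorination takes in 6-alkyl-2,4-dihydroxyaryl carbonyl compounds, and gives the 5-chloro diol F6. I2/HIO3 can then enter only C7, giving the chloro iodo diol F7.
- The operations of steps 17–21 follow. Benzylation gives the chloro iodo benzyl ether F8 and methylation the chloro aryl iodide F9. Negishi coupling with 22 gives the chloro bromofuran F10. Suzuki coupling with 24 under PdCl2(dppf), which leaves the hindered aryl chloride alone, gives the chloro bifuran F11. The aryne cascade then leads through the chloro bis-adduct F12 to the chloro bis-naphthol F13.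
- Hydrogenolysis of F13 over Pd/C with added Et3N removes the chlorine together with the three benzyl groups and comes back to the route at 36.

Step 23.
- What may go wrong: slow loss of the trifluoroacetyl group from the hindered nitrogen. Hydrazone formation at the acetyl group may compete with ring closure. The free 6',6''-linked binaphthol may oxidise in air in the basic medium.
- Fallback: unmask the nitrogens while the three phenols are still benzylated and change the debenzylation method. It sets out from 35.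
- N2H4·H2O in refluxing EtOH, followed by K2CO3/MeOH–H2O if the amide persists, gives tri-O-benzyl korundamine A F14, which is easier to handle and purify.
- The C=N bond now rules out hydrogenolysis, so the benzyl ethers are cleaved with BCl3 and pentamethylbenzene in CH2Cl2 at −78 °C. At this temperature the methyl ethers next to N or peri to OH should survive. This comes back to the route at 38.

**Further compounds**
F1 | step 21 | ring T bromo-oxabicycle (3-bromo-5-methoxy-7-methyl-1,4-epoxy-1,4-dihydronaphthalene with ring T on C1, bridgeheads mixed) | BrC1=CC2(c3c(OCc4ccccc4)cc(OCc4ccccc4)c4c3C[C@@H](C)N(C(=O)C(F)(F)F)[C@@H]4C)OC1c1c(OC)cc(C)cc12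
F2 | step 21 | ring T 2-bromo-1-naphthol | Brc1cc(-c2c(OCc3ccccc3)cc(OCc3ccccc3)c3c2C[C@@H](C)N(C(=O)C(F)(F)F)[C@@H]3C)c2cc(C)cc(OC)c2c1O
F3 | step 21 | ring D bromo-oxabicycle (bridgeheads mixed) | CC(=O)c1c(OC)c(C23C=C(Br)C(O2)c2c(OC)cc(C)cc23)c(OCc2ccccc2)cc1C[C@@H](C)N1C(=O)c2ccccc2C1=O
F4 | step 21 | ring D 2-bromo-1-naphthol | CC(=O)c1c(OC)c(-c2cc(Br)c(O)c3c(OC)cc(C)cc23)c(OCc2ccccc2)cc1C[C@@H](C)N1C(=O)c2ccccc2C1=O
F5 | step 21 | ring T naphthol boronate | CC1(C)OB(OC1(C)C)c1cc(-c2c(OCc3ccccc3)cc(OCc3ccccc3)c3c2C[C@@H](C)N(C(=O)C(F)(F)F)[C@@H]3C)c2cc(C)cc(OC)c2c1O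
F6 | step 16 | 5-chloro diol, (R)-2-{1-[2-acetyl-6-chloro-3,5-dihydroxyphenyl]propan-2-yl}isoindoline-1,3-dione | CC(=O)c1c(O)cc(O)c(Cl)c1C[C@@H](C)N1C(=O)c2ccccc2C1=O
F7 | step 16 | chloro iodo diol | CC(=O)c1c(O)c(I)c(O)c(Cl)c1C[C@@H](C)N1C(=O)c2ccccc2C1=O
F8 | step 16 | chloro iodo benzyl ether | CC(=O)c1c(O)c(I)c(OCc2ccccc2)c(Cl)c1C[C@@H](C)N1C(=O)c2ccccc2C1=O
F9 | step 16 | chloro aryl iodide | CC(=O)c1c(OC)c(I)c(OCc2ccccc2)c(Cl)c1C[C@@H](C)N1C(=O)c2ccccc2C1=O
F10 | step 16 | chloro bromofuran | CC(=O)c1c(OC)c(-c2cc(Br)co2)c(OCc2ccccc2)c(Cl)c1C[C@@H](C)N1C(=O)c2ccccc2C1=O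
F11 | step 16 | chloro bifuran | CC(=O)c1c(OC)c(-c2cc(-c3coc(-c4c(OCc5ccccc5)cc(OCc5ccccc5)c5c4C[C@@H](C)N(C(=O)C(F)(F)F)[C@@H]5C)c3)co2)c(OCc2ccccc2)c(Cl)c1C[C@@H](C)N1C(=O)c2ccccc2C1=O
F12 | step 16 | chloro bis-adduct (bridgeheads mixed) | CC(=O)c1c(OC)c(C23C=C(C4=CC5(c6c(OCc7ccccc7)cc(OCc7ccccc7)c7c6C[C@@H](C)N(C(=O)C(F)(F)F)[C@@H]7C)OC4c4c(OC)cc(C)cc45)C(O2)c2c(OC)cc(C)cc23)c(OCc2ccccc2)c(Cl)c1C[C@@H](C)N1C(=O)c2ccccc2C1=O
F13 | step 16 | chloro bis-naphthol | CC(=O)c1c(OC)c(-c2cc(-c3cc(-c4c(OCc5ccccc5)cc(OCc5ccccc5)c5c4C[C@@H](C)N(C(=O)C(F)(F)F)[C@@H]5C)c4cc(C)cc(OC)c4c3O)c(O)c3c(OC)cc(C)cc23)c(OCc2ccccc2)c(Cl)c1C[C@@H](C)N1C(=O)c2ccccc2C1=O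
F14 | step 23 | tri-O-benzyl korundamine A | COc1c2c(cc(OCc3ccccc3)c1-c1cc(-c3cc(-c4c(OCc5ccccc5)cc(OCc5ccccc5)c5c4C[C@@H](C)N[C@@H]5C)c4cc(C)cc(OC)c4c3O)c(O)c3c(OC)cc(C)cc13)C[C@@H](C)N=C2C
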